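**Retrosynthetic overview**
- Target 25 comes from alkyne 24 by syn semi-hydrogenation. 24 comes from the tert-butyl ester 20 by acidolysis and decarboxylation, which resets C4 and lets C3 follow.
- The only ring, the 1,2-dioxane O1–O2–C3–C4–C5–C6, is formed in one operation from alkene 12, keto diester 17 and O2 by a manganese-mediated aerobic radical annulation (bonds C4–C5, C6–O1, O2–C3).
- The feature that carries the plan: the 1,2-dioxan-3-ol ring is a ketone carbonyl (C3) with its methyl-bearing α-carbon (C4), a 1,1-disubstituted alkene (C5 as the CH2 end, C6 as the quaternary end) and one O2 molecule (O1, O2).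
- 12 comes from tosylate 10 (C8 centre set by an Evans methallylation) and the Grignard reagent of bromide 4 by copper-catalysed alkyl–alkyl coupling. 17 comes from the malonic half ester 14 and Meldrum's acid.

Key step: step 8

Remark: C4 and C6 cannot be steered in step 8, so 19–23 are drawn with the ring centres open (C8 is R throughout), and 24 is the (3S,4R,6S) isomer isolated in step 9. Locants C1–C16 run from the ester carbonyl and coincide with the ring locants at C3–C6.

**Route**

Step 1
Reactants: 1 phenylacetylene; 2 1,5-dibromopentane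
Product: 4 7-bromo-1-phenylhept-1-yne, via lithium phenylacetylide 3 (not isolated)
Conditions: n-BuLi, THF, −78 °C; then 2 (4 equiv), DMPU, −78 °C to rt
Reagents that add atoms: none
Why: SN2 alkylation of a lithium acetylide by a primary bromide, in which the large excess of the dibromide should suppress double alkylation.

Step 2
Reactants: 5 (4R)-4-benzyl-3-propanoyl-1,3-oxazolidin-2-one; 6 3-bromo-2-methylprop-1-ene
Product: 8 (4R)-4-benzyl-3-[(2S)-2,4-dimethylpent-4-enoyl]-1,3-oxazolidin-2-one, via sodium Z-enolate 7 (not isolated)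
Conditions: NaN(SiMe3)2, THF, −78 °C; then 6 (3 equiv), −78 to −45 °C
Reagents that add atoms: none
Why: Evans asymmetric alkylation, in which the chelated Z-enolate is attacked by the allylic bromide on the face away from the benzyl group of the (R)-auxiliary, setting the (2S) centre that becomes C8 of the target.

Step 3
Reactants: 8 (4R)-4-benzyl-3-[(2S)-2,4-dimethylpent-4-enoyl]-1,3-oxazolidin-2-one
Product: 9 (2S)-2,4-dimethylpent-4-en-1-ol
Conditions: LiBH4, H2O (1 equiv), Et2O, 0 °C
Reagents that add atoms: none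
Why: Reductive cleavage of the N-acyl oxazolidinone by borohydride at the exocyclic carbonyl should give the primary alcohol without touching the stereocentre and return the auxiliary.

Step 4
Reactants: 9 (2S)-2,4-dimethylpent-4-en-1-ol
Product: 10 (2S)-2,4-dimethylpent-4-en-1-yl 4-methylbenzenesulfonate
Conditions: TsCl, Et3N, DMAP (cat.), CH2Cl2, 0 °C to rt
Reagents that add atoms: 4-methylbenzenesulfonyl chloride, Cc1ccc(cc1)S(=O)(=O)Cl
Why: Sulfonylation of an unhindered primary alcohol, which also turns the volatile alcohol into a non-volatile electrophile.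

Step 5
Reactants: 4 7-bromo-1-phenylhept-1-yne; 10 (2S)-2,4-dimethylpent-4-en-1-yl 4-methylbenzenesulfonate
Product: 12 (4R)-2,4-dimethyl-12-phenyldodec-1-en-11-yne, via Grignard reagent 11 (not isolated)
Conditions: 4 (1.5 equiv), Mg, THF, 40 °C; then 10, Li2CuCl4 (5 mol%), THF, −20 °C to rt
Reagents that add atoms: none
Why: Copper-catalysed sp3–sp3 cross-coupling of a primary alkyl Grignard reagent with a primary tosylate (Kochi–Schlosser type), which leaves the β-stereocentre untouched (its descriptor changes from S to R only through the priority change).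

Step 6
Reactants: 13 2,2,5-trimethyl-1,3-dioxane-4,6-dione
Product: 14 3-tert-butoxy-2-methyl-3-oxopropanoic acid (racemic)
Conditions: t-BuOH, 83 °C
Reagents that add atoms: tert-butanol, CC(C)(C)O
Why: Alcoholysis of a Meldrum's acid derivative, in which ring opening by the alcohol with loss of acetone gives the malonic half ester.

Step 7
Reactants: 14 3-tert-butoxy-2-methyl-3-oxopropanoic acid; 15 2,2-dimethyl-1,3-dioxane-4,6-dione
Product: 17 1-tert-butyl 5-methyl 2-methyl-3-oxopentanedioate (racemic at the labile centre), via acyl Meldrum's acid 16 (not isolated)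
Conditions: DCC, DMAP, CH2Cl2, 0 °C to rt, filter; then MeOH, 65 °C
Reagents that add atoms: methanol, CO
Why: C-acylation of Meldrum's acid by the carbodiimide-activated acid, then methanolysis of the acyl Meldrum's acid through its acylketene with loss of acetone and CO2, a standard β-keto ester synthesis that the tert-butyl ester should survive.

Step 8
Reactants: 12 (4R)-2,4-dimethyl-12-phenyldodec-1-en-11-yne; 17 1-tert-butyl 5-methyl 2-methyl-3-oxopentanedioate; 18 dioxygen
Product: 20 tert-butyl 3-hydroxy-3-(2-methoxy-2-oxoethyl)-4,6-dimethyl-6-[(2R)-2-methyl-10-phenyldec-9-yn-1-yl]-1,2-dioxane-4-carboxylate (C4/C6 diastereomer mixture), via open-chain hydroperoxide 19 (not isolated)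
Conditions: 17 (2 equiv), Mn(OAc)3·2H2O (0.2 equiv), AcOH, dry air (1 atm), 23 °C
Reagents that add atoms: none
Why: Trivalent manganese oxidises the enol of 17 at the methyl-bearing α-carbon to an electrophilic tertiary radical, which adds to the CH2 terminus of 12 (C4–C5); the tertiary C6 radical captures O2 (C6–O1), the peroxyl radical is reduced by divalent manganese with return of the trivalent metal, and hydroperoxide 19 adds to the C3 ketone (O2–C3). The closest known reaction type is the manganese-mediated aerobic peroxycyclisation of 1,3-dicarbonyl compounds with 1,1-disubstituted alkenes to 1,2-dioxan-3-ols. The 1,2-dioxane ring closes by 6-exo-trig attack of the hydroperoxide oxygen on the ketone carbonyl, a reversible hemiketalisation. C3 is under thermodynamic control (anomeric, axial hydroxyl), C4 is a quaternary centre formed without control and erased in step 9, and C6 arises by attack of O2 on a planar radical that the C8 centre cannot bias, so both C6 epimers are expected. The step needs oxidation at C4 and not at the C2 methylene, which the more easily oxidised α-substituted enol and the more stabilised tertiary radical should favour, and it needs attack at the alkene CH2, which the unhindered terminus and the tertiary adduct radical secure. The aryl alkyne is a much poorer acceptor for the electrophilic radical than the 1,1-dialkyl alkene, which is why the tail is carried at the alkyne level, and 17 is used in excess because its own α-oxygenation competes.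

Step 9
Reactants: 20 tert-butyl 3-hydroxy-3-(2-methoxy-2-oxoethyl)-4,6-dimethyl-6-[(2R)-2-methyl-10-phenyldec-9-yn-1-yl]-1,2-dioxane-4-carboxylate
Product: 24 methyl 2-[(3S,4R,6S)-3-hydroxy-4,6-dimethyl-6-[(2R)-2-methyl-10-phenyldec-9-yn-1-yl]-1,2-dioxan-3-yl]acetate, via dioxanol carboxylic acid 21 (not isolated), via ring-opened keto acid 22 (not isolated), via hydroperoxy keto ester 23 (not isolated)
Conditions: TFA/CH2Cl2 (1:4), 0 °C to rt; evaporate; toluene, 40 °C; then preparative HPLC (silica) to remove the C6 epimer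
Reagents that add atoms: none
Why: Acidolysis of the tert-butyl ester gives acid 21, whose ring-opened β-keto acid tautomer 22 decarboxylates in the usual way; hydroperoxy ketone 23 recloses by hemiketalisation, C4 is set at ketonisation and can equilibrate through 23 toward the chair with equatorial 4-methyl and equatorial C6 chain, C3 follows with an axial anomeric hydroxyl, and the C6 epimer carried from step 8 (with any 4-epimer) is removed by chromatography.

Step 10
Reactants: 24 methyl 2-[(3S,4R,6S)-3-hydroxy-4,6-dimethyl-6-[(2R)-2-methyl-10-phenyldec-9-yn-1-yl]-1,2-dioxan-3-yl]acetate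
Product: 25 methyl 2-[(3S,4R,6S)-3-hydroxy-4,6-dimethyl-6-[(2R,9Z)-2-methyl-10-phenyldec-9-en-1-yl]-1,2-dioxan-3-yl]acetate
Conditions: H2 (1 atm), Pd/CaCO3 poisoned with Pb(OAc)2, quinoline, EtOAc, 0 °C to rt, stopped after 1 equiv H2
Reagents that add atoms: none
Why: Lindlar semi-hydrogenation delivers both hydrogens syn on the catalyst surface to give the Z-styrene, and the poisoned palladium should leave the dialkyl peroxide bond and the ester intact.

**Compound list**
1 | phenylacetylene | C#Cc1ccccc1 | starting material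
2 | 1,5-dibromopentane | BrCCCCCBr | starting material
3 | lithium phenylacetylide | [Li]C#Cc1ccccc1 | intermediate
4 | 7-bromo-1-phenylhept-1-yne | BrCCCCCC#Cc1ccccc1 | intermediate
5 | (4R)-4-benzyl-3-propanoyl-1,3-oxazolidin-2-one | CCC(=O)N1[C@H](Cc2ccccc2)COC1=O | starting material
6 | 3-bromo-2-methylprop-1-ene | C=C(C)CBr | starting material
7 | sodium (1Z)-1-[(4R)-4-benzyl-2-oxo-1,3-oxazolidin-3-yl]prop-1-en-1-olate | C/C=C(\[O-])N1[C@H](Cc2ccccc2)COC1=O.[Na+] | intermediate
8 | (4R)-4-benzyl-3-[(2S)-2,4-dimethylpent-4-enoyl]-1,3-oxazolidin-2-one | C=C(C)C[C@H](C)C(=O)N1[C@H](Cc2ccccc2)COC1=O | intermediate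
9 | (2S)-2,4-dimethylpent-4-en-1-ol | C=C(C)C[C@H](C)CO | intermediate
10 | (2S)-2,4-dimethylpent-4-en-1-yl 4-methylbenzenesulfonate | C=C(C)C[C@H](C)COS(=O)(=O)c1ccc(C)cc1 | intermediate
11 | bromo(7-phenylhept-6-yn-1-yl)magnesium | Br[Mg]CCCCCC#Cc1ccccc1 | intermediate
12 | (4R)-2,4-dimethyl-12-phenyldodec-1-en-11-yne | C=C(C)C[C@H](C)CCCCCCC#Cc1ccccc1 | intermediate
13 | 2,2,5-trimethyl-1,3-dioxane-4,6-dione | CC1C(=O)OC(C)(C)OC1=O | starting material
14 | 3-tert-butoxy-2-methyl-3-oxopropanoic acid (racemic) | CC(C(=O)O)C(=O)OC(C)(C)C | intermediate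
15 | 2,2-dimethyl-1,3-dioxane-4,6-dione (Meldrum's acid) | CC1(C)OC(=O)CC(=O)O1 | starting material
16 | tert-butyl 3-(2,2-dimethyl-4,6-dioxo-1,3-dioxan-5-ylidene)-3-hydroxy-2-methylpropanoate | CC(C(=O)OC(C)(C)C)C(O)=C1C(=O)OC(C)(C)OC1=O | intermediate
17 | 1-tert-butyl 5-methyl 2-methyl-3-oxopentanedioate (racemic) | COC(=O)CC(=O)C(C)C(=O)OC(C)(C)C | intermediate
18 | dioxygen | O=O | starting material
19 | 1-tert-butyl 5-methyl 2-[(4R)-2-hydroperoxy-2,4-dimethyl-12-phenyldodec-11-yn-1-yl]-2-methyl-3-oxopentanedioate (epimers at both new centres) | COC(=O)CC(=O)C(C)(CC(C)(OO)C[C@H](C)CCCCCCC#Cc1ccccc1)C(=O)OC(C)(C)C | intermediate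
20 | tert-butyl 3-hydroxy-3-(2-methoxy-2-oxoethyl)-4,6-dimethyl-6-[(2R)-2-methyl-10-phenyldec-9-yn-1-yl]-1,2-dioxane-4-carboxylate (diastereomers at C4 and C6) | COC(=O)CC1(O)OOC(C)(C[C@H](C)CCCCCCC#Cc2ccccc2)CC1(C)C(=O)OC(C)(C)C | intermediate
21 | 3-hydroxy-3-(2-methoxy-2-oxoethyl)-4,6-dimethyl-6-[(2R)-2-methyl-10-phenyldec-9-yn-1-yl]-1,2-dioxane-4-carboxylic acid | COC(=O)CC1(O)OOC(C)(C[C@H](C)CCCCCCC#Cc2ccccc2)CC1(C)C(=O)O | intermediate
22 | 2-[(4R)-2-hydroperoxy-2,4-dimethyl-12-phenyldodec-11-yn-1-yl]-5-methoxy-2-methyl-3,5-dioxopentanoic acid | COC(=O)CC(=O)C(C)(CC(C)(OO)C[C@H](C)CCCCCCC#Cc1ccccc1)C(=O)O | intermediate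
23 | methyl (8R)-6-hydroperoxy-4,6,8-trimethyl-3-oxo-16-phenylhexadec-15-ynoate | COC(=O)CC(=O)C(C)CC(C)(OO)C[C@H](C)CCCCCCC#Cc1ccccc1 | intermediate
24 | methyl 2-[(3S,4R,6S)-3-hydroxy-4,6-dimethyl-6-[(2R)-2-methyl-10-phenyldec-9-yn-1-yl]-1,2-dioxan-3-yl]acetate | COC(=O)C[C@]1(O)OO[C@@](C)(C[C@H](C)CCCCCCC#Cc2ccccc2)C[C@H]1C | intermediate
25 | methyl 2-[(3S,4R,6S)-3-hydroxy-4,6-dimethyl-6-[(2R,9Z)-2-methyl-10-phenyldec-9-en-1-yl]-1,2-dioxan-3-yl]acetate | COC(=O)C[C@]1(O)OO[C@@](C)(C[C@H](C)CCCCCC/C=C\c2ccccc2)C[C@H]1C | target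

**Step count**
Total: 10 steps. Longest linear sequence: 7 steps (steps 2, 3, 4, 5, 8, 9, 10).

**Steps most likely to fail**

1. Step 8. Oxidation may also start at the C2 methylene of 17, the C4 radical may be oxygenated before it meets the alkene, and C6 forms without facial bias. The fallback sets out from 12 and returns at 23 (and so at 24). It builds C4–C5 by enolate alkylation and C6–O by cobalt-mediated hydroperoxysilylation.
   - Epoxidation of 12 (mCPBA, NaHCO3, CH2Cl2) would give 2-methyl-2-[(2R)-2-methyl-10-phenyldec-9-yn-1-yl]oxirane F1.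
   - Isomerisation with diethylaluminium 2,2,6,6-tetramethylpiperidide (toluene, 0 °C) would give the allylic alcohol (4R)-4-methyl-2-methylidene-12-phenyldodec-11-yn-1-ol F2.
   - An Appel reaction (CBr4, PPh3, CH2Cl2) would give (4R)-2-(bromomethyl)-4-methyl-12-phenyldodec-1-en-11-yne F3.
   - γ-Alkylation of the dianion of methyl 3-oxopentanoate (NaH, then n-BuLi, THF, 0 °C) with F3 would form C4–C5 without ambiguity and give methyl (8R)-4,8-dimethyl-6-methylidene-3-oxo-16-phenylhexadec-15-ynoate F4.
   - Isayama–Mukaiyama hydroperoxysilylation (Co(acac)2, Et3SiH, O2, 1,2-dichloroethane, rt) would place the peroxide at tertiary C6 and give methyl (8R)-4,6,8-trimethyl-3-oxo-16-phenyl-6-[(triethylsilyl)peroxy]hexadec-15-ynoate F5.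
   - Dilute HCl in THF/H2O would free hydroperoxide 23, which closes to 24. Both C6 epimers would again form and be separated as in step 9.

2. Step 9. Acid may ionise the peroxyhemiketal at C3 and trigger dehydration or O–O heterolysis before the ester is cleaved, and ring opening to the β-keto acid may be too slow for clean decarboxylation. The fallback sets out from 13 and returns at 21. It replaces acidolysis by fluoride-triggered unmasking.
   - Ring opening of 13 with 2-(trimethylsilyl)ethanol (toluene, 90 °C) would give 2-methyl-3-oxo-3-[2-(trimethylsilyl)ethoxy]propanoic acid F6.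
   - Condensation with 15 (DCC, DMAP) would give the acyl Meldrum's acid 2-(trimethylsilyl)ethyl 3-(2,2-dimethyl-4,6-dioxo-1,3-dioxan-5-ylidene)-3-hydroxy-2-methylpropanoate F7, and methanolysis would give 5-methyl 1-[2-(trimethylsilyl)ethyl] 2-methyl-3-oxopentanedioate F8.
   - Peroxyannulation of F8 with 12 and 18 under the conditions of step 8 would give 2-(trimethylsilyl)ethyl 3-hydroxy-3-(2-methoxy-2-oxoethyl)-4,6-dimethyl-6-[(2R)-2-methyl-10-phenyldec-9-yn-1-yl]-1,2-dioxane-4-carboxylate F9.
   - Bu4NF buffered with AcOH (THF, 0 °C), then a pH 5 buffer, would release acid 21 without strong acid; it should decarboxylate to 24 on gentle warming.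

3. Step 10. The O–O bond may be hydrogenolysed, most probably through the ring-opened hydroperoxide tautomer, and the styrene may be over-reduced or isomerised from Z to E. The fallback sets out from 24 and returns at 25. It locks the ring before the reduction.
   - N-(Trimethylsilyl)imidazole (CH2Cl2, rt) would give the trimethylsilyl peroxyketal methyl 2-[(3R,4R,6S)-4,6-dimethyl-6-[(2R)-2-methyl-10-phenyldec-9-yn-1-yl]-3-(trimethylsilyloxy)-1,2-dioxan-3-yl]acetate F10, which has no hydroperoxide tautomer.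
   - Semi-hydrogenation over Pd/CaCO3 poisoned with Pb(OAc)2 would give the Z-alkene methyl 2-[(3R,4R,6S)-4,6-dimethyl-6-[(2R,9Z)-2-methyl-10-phenyldec-9-en-1-yl]-3-(trimethylsilyloxy)-1,2-dioxan-3-yl]acetate F11.
   - AcOH/THF/H2O at rt would remove the silyl group and give 25.

**Further compounds**
F1 | step 8 | 2-methyl-2-[(2R)-2-methyl-10-phenyldec-9-yn-1-yl]oxirane (both epimers at the oxirane carbon) | CC1(C[C@H](C)CCCCCCC#Cc2ccccc2)CO1
F2 | step 8 | (4R)-4-methyl-2-methylidene-12-phenyldodec-11-yn-1-ol | C=C(CO)C[C@H](C)CCCCCCC#Cc1ccccc1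
F3 | step 8 | (4R)-2-(bromomethyl)-4-methyl-12-phenyldodec-1-en-11-yne | C=C(CBr)C[C@H](C)CCCCCCC#Cc1ccccc1
F4 | step 8 | methyl (8R)-4,8-dimethyl-6-methylidene-3-oxo-16-phenylhexadec-15-ynoate (C4 epimers) | COC(=O)CC(=O)C(C)CC(=C)C[C@H](C)CCCCCCC#Cc1ccccc1
F5 | step 8 | methyl (8R)-4,6,8-trimethyl-3-oxo-16-phenyl-6-[(triethylsilyl)peroxy]hexadec-15-ynoate (C4 and C6 epimers) | COC(=O)CC(=O)C(C)CC(C)(OO[Si](CC)(CC)CC)C[C@H](C)CCCCCCC#Cc1ccccc1
F6 | step 9 | 2-methyl-3-oxo-3-[2-(trimethylsilyl)ethoxy]propanoic acid | CC(C(=O)O)C(=O)OCC[Si](C)(C)C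
F7 | step 9 | 2-(trimethylsilyl)ethyl 3-(2,2-dimethyl-4,6-dioxo-1,3-dioxan-5-ylidene)-3-hydroxy-2-methylpropanoate | CC(C(=O)OCC[Si](C)(C)C)C(O)=C1C(=O)OC(C)(C)OC1=O
F8 | step 9 | 5-methyl 1-[2-(trimethylsilyl)ethyl] 2-methyl-3-oxopentanedioate | COC(=O)CC(=O)C(C)C(=O)OCC[Si](C)(C)C
F9 | step 9 | 2-(trimethylsilyl)ethyl 3-hydroxy-3-(2-methoxy-2-oxoethyl)-4,6-dimethyl-6-[(2R)-2-methyl-10-phenyldec-9-yn-1-yl]-1,2-dioxane-4-carboxylate (C4 and C6 diastereomers) | COC(=O)CC1(O)OOC(C)(C[C@H](C)CCCCCCC#Cc2ccccc2)CC1(C)C(=O)OCC[Si](C)(C)C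
F10 | step 10 | methyl 2-[(3R,4R,6S)-4,6-dimethyl-6-[(2R)-2-methyl-10-phenyldec-9-yn-1-yl]-3-(trimethylsilyloxy)-1,2-dioxan-3-yl]acetate | COC(=O)C[C@]1(O[Si](C)(C)C)OO[C@@](C)(C[C@H](C)CCCCCCC#Cc2ccccc2)C[C@H]1C
F11 | step 10 | methyl 2-[(3R,4R,6S)-4,6-dimethyl-6-[(2R,9Z)-2-methyl-10-phenyldec-9-en-1-yl]-3-(trimethylsilyloxy)-1,2-dioxan-3-yl]acetate | COC(=O)C[C@]1(O[Si](C)(C)C)OO[C@@](C)(C[C@H](C)CCCCCC/C=C\c2ccccc2)C[C@H]1C
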